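**Plan**
- Retrosynthesis: one operation cuts both the aryl–vinyl bond C4–C4a of the 1,2-dihydronaphthalene (ring B) and the O1–C2 lactone bond of the 2-pyranone. The open chain is then cut at pyranone C3–C4 (malonate carbon plus a 2-oxobutenoate), at C3–C4 of ring B (a formyl carbon) and at C1–C2 (Michael bond), leaving an arylidene malonate and a succinic semialdehyde ester.
- Enabling feature: C4a is the catechol-ring carbon para to the C7 oxygen and stands in a six-membered relation to C4, which is at the aldehyde level. The pyranone is the enol lactone of a 2-hydroxymuconic acid attached to C1 through its C3, so a malonate carbon can serve as pyranone C3, the second ester being a helper that leaves as CO2.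
- Forward order: the chain is assembled with no ring formed (Knoevenagel, Michael addition, formylation, vinylogous substitution); one acid operation then closes ring B and the pyranone ring and removes every protecting and activating group.
- Stereochemistry: C1 and C2 are set together in the amine-catalysed Michael addition (catalyst control; the syn adduct is the trans-1,2 arrangement of ring B) and are not touched again.

Key step: step 8

Assumption: the acetonide-protected aldehyde, tert-butyl 4-oxobutanoate and tert-butyl chlorooxoacetate are taken as purchasable, and the facial selectivity of the enamine addition to the arylidene malonate is taken to be that established for nitroalkene acceptors.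

Step 1
Reactants: 1 2,2-dimethyl-1,3-benzodioxole-5-carbaldehyde; 2 di-tert-butyl malonate
Product: 3 di-tert-butyl 2-[(2,2-dimethyl-1,3-benzodioxol-5-yl)methylidene]propanedioate
Conditions: piperidine (cat.), AcOH (cat.), PhMe, reflux, Dean–Stark
Reagents that add atoms: none
Why: Knoevenagel condensation, driven by azeotropic removal of water, should give the arylidene malonate that later supplies C1, pyranone C3 and the lactone carbonyl; no stereocentre is formed.

Step 2
Reactants: 3 arylidene malonate; 4 tert-butyl 4-oxobutanoate (excess)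
Product: 5 di-tert-butyl 2-[(1S,2S)-4-tert-butoxy-1-(2,2-dimethyl-1,3-benzodioxol-5-yl)-2-formyl-4-oxobutyl]propanedioate
Conditions: (R)-2-[diphenyl(trimethylsilyloxy)methyl]pyrrolidine (20 mol %), PhCO2H (20 mol %), PhMe, 4 °C to rt
Reagents that add atoms: none
Why: Enamine-catalysed asymmetric Michael addition of an aldehyde to an arylidene malonate: the (E)-enamine of 4, shielded on one face by the CPh2(OSiMe3) group, should add through an acyclic synclinal transition state, setting C2 (enamine face) and C1 (acceptor face) together as the syn adduct, which is the trans-1,2 relationship of ring B.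

Step 3
Reactants: 5 aldehyde
Product: 6 (2S,3S)-5-tert-butoxy-2-(2-tert-butoxy-2-oxoethyl)-4-(tert-butoxycarbonyl)-3-(2,2-dimethyl-1,3-benzodioxol-5-yl)-5-oxopentanoic acid
Conditions: NaClO2, NaH2PO4, 2-methylbut-2-ene, t-BuOH/H2O, 0 °C to rt
Reagents that add atoms: sodium chlorite, [Na+].[O-]Cl=O
Why: Pinnick oxidation should convert only the aldehyde into the acid under buffered conditions, without epimerising the α-stereocentre or touching the malonate, tert-butyl esters or acetonide.

Step 4
Reactants: 6 acid
Product: 7 (2R,3S)-5-tert-butoxy-4-(tert-butoxycarbonyl)-2-[(Z)-1-(tert-butoxycarbonyl)-2-hydroxyethenyl]-3-(2,2-dimethyl-1,3-benzodioxol-5-yl)-5-oxopentanoic acid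
Conditions: LiN(i-Pr)2 (3.3 equiv), THF, −78 to −40 °C; HCO2Et, −78 to 0 °C; cold 1 M HCl
Reagents that add atoms: ethyl formate, CCOC=O
Why: Crossed Claisen formylation: the carboxyl group, the malonate C–H and then the CH2 next to the tert-butyl ester should be deprotonated in that order (as in the dianions of 2-substituted succinic acid 4-tert-butyl esters), the carboxylate keeping C2–H from enolising, and C-formylation brings in C4 as a hydroxymethylene group.

Step 5
Reactants: 7 hydroxymethylene acid
Product: 8 methyl (2R,3S)-5-tert-butoxy-4-(tert-butoxycarbonyl)-2-[(E)-1-(tert-butoxycarbonyl)-2-methoxyethenyl]-3-(2,2-dimethyl-1,3-benzodioxol-5-yl)-5-oxopentanoate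
Conditions: Me3SiCHN2 (excess), MeOH/PhMe 1:4, 0 °C to rt
Reagents that add atoms: (trimethylsilyl)diazomethane, C[Si](C)(C)C=[N+]=[N-]
Why: Diazoalkane methylation should esterify the acid (the methyl ester kept in the target) and O-methylate the acidic formyl ester enol to a β-methoxyacrylate, while the much less acidic malonate C–H stays; the enol ether geometry is of no consequence.

Step 6
Reactants: 9 ethyl vinyl ether; 10 tert-butyl 2-chloro-2-oxoacetate
Product: 11 tert-butyl (3E)-4-ethoxy-2-oxobut-3-enoate
Conditions: pyridine (1.2 equiv), CH2Cl2, 0 °C to rt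
Reagents that add atoms: none
Why: C-acylation of an enol ether by an oxalyl half-ester chloride followed by loss of HCl (β-alkoxyvinyl ketone synthesis) should give the four-carbon pyranone building block; pyridine keeps HCl from the tert-butyl ester.

Step 7
Reactants: 8 malonate; 11 β-ethoxyvinyl keto ester
Product: 12 8-tert-butyl 1-methyl (2R,3R,5E)-4,4-bis(tert-butoxycarbonyl)-2-[(E)-1-(tert-butoxycarbonyl)-2-methoxyethenyl]-3-(2,2-dimethyl-1,3-benzodioxol-5-yl)-7-oxooct-5-enedioate
Conditions: KOt-Bu (0.2 equiv), THF, −20 to 0 °C; AcOH quench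
Reagents that add atoms: none
Why: Vinylogous nucleophilic substitution (conjugate addition–elimination of a malonate on a β-alkoxyvinyl ketone): only the malonate C–H is deprotonated, its anion should add to the unhindered β-carbon of 11 and expel ethoxide, which carries the chain, whereas attack on the molecule's own β-methoxyacrylate would be a geometrically disfavoured 5-endo-trig closure; no stereocentre is touched.

Step 8
Reactants: 12 open-chain precursor
Product: 15 CNP0239263.1 [(1R,2R)-1-(6-carboxy-2-oxo-2H-pyran-3-yl)-6,7-dihydroxy-2-(methoxycarbonyl)-1,2-dihydronaphthalene-3-carboxylic acid], via ring-closed tetraacid 13 (not isolated), via hydroxymuconic acid 14 (not isolated)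
Conditions: CF3CO2H/CH2Cl2 1:1, 0 °C to rt, argon; then H2O (10 vol %), 40 °C
Reagents that add atoms: none
Why: In anhydrous CF3CO2H the β-methoxyacrylate of 12 should be protonated at C3 to an oxocarbenium ion at C4, which the ring carbon para to the C7 oxygen (C4a) attacks, and loss of methanol gives the C3=C4 bond of ring B while the four tert-butyl esters are cleaved to 13. After water is added the acetonide is hydrolysed, the geminal diacid (a vinylogous β-keto acid) loses CO2 to the 2-hydroxymuconic acid 14, and its enol oxygen lactonises onto the carboxyl group left on the former malonate carbon to give the 2-pyranone. The closest known reaction types are the Friedel–Crafts (Bradsher-type) cyclodehydration of α-formyl 4-arylbutanoates to 3,4-dihydronaphthalene-2-carboxylates and the acid-induced closure of oxalocrotonic acid to 2-pyranone-6-carboxylic acid. Ring B closes by 6-exo-trig attack of the arene on the oxocarbenium carbon and the pyranone by 6-exo-trig acyl substitution. No stereocentre is formed; C1 and C2 keep the configuration from step 2, and trans is also the more stable arrangement should C2 enolise. The arene must choose C4 over the enone of the other arm and C4a over C8: the oxocarbenium ion is far more electrophilic than the enone (whose β-carbon sits next to a quaternary centre and could only close a five-membered ring), C4a is para to oxygen and unhindered whereas C8 lies between the side chain and an oxygen, and keeping water out until ring B has closed avoids a free β-formyl acid that could lose the C3 carboxyl group.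

**Compound list**
1 | 2,2-dimethyl-1,3-benzodioxole-5-carbaldehyde | O=Cc1ccc2OC(C)(C)Oc2c1 | starting material
2 | di-tert-butyl malonate | CC(C)(C)OC(=O)CC(=O)OC(C)(C)C | starting material
3 | di-tert-butyl 2-[(2,2-dimethyl-1,3-benzodioxol-5-yl)methylidene]propanedioate | CC(C)(C)OC(=O)C(=Cc1ccc2OC(C)(C)Oc2c1)C(=O)OC(C)(C)C | intermediate
4 | tert-butyl 4-oxobutanoate | O=CCCC(=O)OC(C)(C)C | starting material
5 | di-tert-butyl 2-[(1S,2S)-4-tert-butoxy-1-(2,2-dimethyl-1,3-benzodioxol-5-yl)-2-formyl-4-oxobutyl]propanedioate | O=C[C@@H](CC(=O)OC(C)(C)C)[C@H](c1ccc2OC(C)(C)Oc2c1)C(C(=O)OC(C)(C)C)C(=O)OC(C)(C)C | intermediate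
6 | (2S,3S)-5-tert-butoxy-2-(2-tert-butoxy-2-oxoethyl)-4-(tert-butoxycarbonyl)-3-(2,2-dimethyl-1,3-benzodioxol-5-yl)-5-oxopentanoic acid | OC(=O)[C@@H](CC(=O)OC(C)(C)C)[C@H](c1ccc2OC(C)(C)Oc2c1)C(C(=O)OC(C)(C)C)C(=O)OC(C)(C)C | intermediate
7 | (2R,3S)-5-tert-butoxy-4-(tert-butoxycarbonyl)-2-[(Z)-1-(tert-butoxycarbonyl)-2-hydroxyethenyl]-3-(2,2-dimethyl-1,3-benzodioxol-5-yl)-5-oxopentanoic acid | OC(=O)[C@@H](/C(=C/O)C(=O)OC(C)(C)C)[C@H](c1ccc2OC(C)(C)Oc2c1)C(C(=O)OC(C)(C)C)C(=O)OC(C)(C)C | intermediate
8 | methyl (2R,3S)-5-tert-butoxy-4-(tert-butoxycarbonyl)-2-[(E)-1-(tert-butoxycarbonyl)-2-methoxyethenyl]-3-(2,2-dimethyl-1,3-benzodioxol-5-yl)-5-oxopentanoate | COC(=O)[C@@H](/C(=C\OC)C(=O)OC(C)(C)C)[C@H](c1ccc2OC(C)(C)Oc2c1)C(C(=O)OC(C)(C)C)C(=O)OC(C)(C)C | intermediate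
9 | ethyl vinyl ether (ethoxyethene) | C=COCC | starting material
10 | tert-butyl 2-chloro-2-oxoacetate | CC(C)(C)OC(=O)C(=O)Cl | starting material
11 | tert-butyl (3E)-4-ethoxy-2-oxobut-3-enoate | CCO/C=C/C(=O)C(=O)OC(C)(C)C | intermediate
12 | 8-tert-butyl 1-methyl (2R,3R,5E)-4,4-bis(tert-butoxycarbonyl)-2-[(E)-1-(tert-butoxycarbonyl)-2-methoxyethenyl]-3-(2,2-dimethyl-1,3-benzodioxol-5-yl)-7-oxooct-5-enedioate | COC(=O)[C@@H](/C(=C\OC)C(=O)OC(C)(C)C)[C@H](c1ccc2OC(C)(C)Oc2c1)C(/C=C/C(=O)C(=O)OC(C)(C)C)(C(=O)OC(C)(C)C)C(=O)OC(C)(C)C | intermediate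
13 | 2-[(1R,2R)-3-carboxy-6,7-(isopropylidenedioxy)-2-(methoxycarbonyl)-1,2-dihydronaphthalen-1-yl]-2-[(E)-3-carboxy-3-oxoprop-1-enyl]propanedioic acid | COC(=O)[C@H]1C(C(=O)O)=Cc2cc3OC(C)(C)Oc3cc2[C@@H]1C(/C=C/C(=O)C(=O)O)(C(=O)O)C(=O)O | intermediate (not isolated)
14 | (2Z,4Z)-2-[(1R,2R)-3-carboxy-6,7-dihydroxy-2-(methoxycarbonyl)-1,2-dihydronaphthalen-1-yl]-5-hydroxyhexa-2,4-dienedioic acid | COC(=O)[C@H]1C(C(=O)O)=Cc2cc(O)c(O)cc2[C@@H]1/C(C(=O)O)=C/C=C(\O)C(=O)O | intermediate (not isolated)
15 | CNP0239263.1, (1R,2R)-1-(6-carboxy-2-oxo-2H-pyran-3-yl)-6,7-dihydroxy-2-(methoxycarbonyl)-1,2-dihydronaphthalene-3-carboxylic acid | COC(=O)[C@H]1C(C(=O)O)=Cc2cc(O)c(O)cc2[C@@H]1c1ccc(C(=O)O)oc1=O | target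

**Step count**
Total steps: 8. Longest linear sequence: 7 steps (steps 1, 2, 3, 4, 5, 7, 8).

**Steps most likely to fail**

Step 8. What may go wrong: the arene may be captured by the wrong electrophile (conjugate Friedel–Crafts attack on the enone arm), the electron-rich ring may be alkylated by tert-butyl cations, or the C3 carboxyl group may be lost by decarboxylation if the enol ether is hydrolysed before ring closure. The fallback sets out from 8 and comes back at 15. Ring B would be closed before the enone arm exists, by Lewis acid Friedel–Crafts cyclisation of 8 with BF3·OEt2 in CH2Cl2 at −40 °C. Under these conditions the tert-butyl esters, the acetonide and the malonate should survive, giving the ring-closed malonate triester F1. The malonate of F1 would then be joined to 11 as in step 7 to give the ring-closed enone F2. CF3CO2H/H2O would finally cleave the esters and the acetonide of F2, decarboxylate and lactonise to 15.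

Step 2. What may go wrong: the electron-rich arylidene malonate flanked by tert-butyl esters may react too slowly with the enamine, so that self-aldol of 4, retro-Michael equilibration and erosion of the syn selectivity take over. The fallback sets out from 1 and 2 and comes back at 6; the two stereocentres would be set one after the other. Wittig reaction of 1 with Ph3P=CHCHO would give the enal F3. Iminium-catalysed Michael addition of 2 to F3 with the same (R)-configured silyl prolinol ether would give the (S)-aldehyde F4, setting C1. Pinnick oxidation would give the acid F5. Acylation of (S)-4-benzyl-1,3-oxazolidin-2-one (pivaloyl mixed anhydride, LiCl, Et3N) would give the imide F6. Deprotonation with NaN(SiMe3)2 (2.1 equiv) and alkylation with tert-butyl bromoacetate (Evans alkylation) would give the alkylated imide F7, with C2 set by the auxiliary. LiOH/H2O2 would release 6.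

Step 7. What may go wrong: the hindered tertiary malonate anion may add reversibly, and the ethoxide set free may reverse the substitution or attack the keto ester, so that the quaternary carbon is not built up. The fallback sets out from 8 and comes back at 12. The malonate of 8 would be added in a conjugate sense (Et3N or catalytic PMe3, CH2Cl2, 0 °C) to the acetylenic keto ester tert-butyl 2-oxobut-3-ynoate F8, itself made from di-tert-butyl oxalate and HC≡CMgBr at −78 °C. Addition to the sp carbon releases no nucleophilic leaving group and would give 12 directly.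

Further compounds
F1 | step 8 | di-tert-butyl 2-[(1S,2R)-3-(tert-butoxycarbonyl)-6,7-(isopropylidenedioxy)-2-(methoxycarbonyl)-1,2-dihydronaphthalen-1-yl]propanedioate | COC(=O)[C@H]1C(C(=O)OC(C)(C)C)=Cc2cc3OC(C)(C)Oc3cc2[C@@H]1C(C(=O)OC(C)(C)C)C(=O)OC(C)(C)C
F2 | step 8 | di-tert-butyl 2-[(1R,2R)-3-(tert-butoxycarbonyl)-6,7-(isopropylidenedioxy)-2-(methoxycarbonyl)-1,2-dihydronaphthalen-1-yl]-2-[(E)-4-tert-butoxy-3,4-dioxobut-1-enyl]propanedioate | COC(=O)[C@H]1C(C(=O)OC(C)(C)C)=Cc2cc3OC(C)(C)Oc3cc2[C@@H]1C(/C=C/C(=O)C(=O)OC(C)(C)C)(C(=O)OC(C)(C)C)C(=O)OC(C)(C)C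
F3 | step 2 | (2E)-3-(2,2-dimethyl-1,3-benzodioxol-5-yl)prop-2-enal | O=C/C=C/c1ccc2OC(C)(C)Oc2c1
F4 | step 2 | di-tert-butyl 2-[(1S)-1-(2,2-dimethyl-1,3-benzodioxol-5-yl)-3-oxopropyl]propanedioate | O=CC[C@H](c1ccc2OC(C)(C)Oc2c1)C(C(=O)OC(C)(C)C)C(=O)OC(C)(C)C
F5 | step 2 | (3S)-5-tert-butoxy-4-(tert-butoxycarbonyl)-3-(2,2-dimethyl-1,3-benzodioxol-5-yl)-5-oxopentanoic acid | OC(=O)C[C@H](c1ccc2OC(C)(C)Oc2c1)C(C(=O)OC(C)(C)C)C(=O)OC(C)(C)C
F6 | step 2 | di-tert-butyl 2-[(1S)-3-[(4S)-4-benzyl-2-oxo-1,3-oxazolidin-3-yl]-1-(2,2-dimethyl-1,3-benzodioxol-5-yl)-3-oxopropyl]propanedioate | O=C(C[C@H](c1ccc2OC(C)(C)Oc2c1)C(C(=O)OC(C)(C)C)C(=O)OC(C)(C)C)N1[C@@H](Cc2ccccc2)COC1=O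
F7 | step 2 | di-tert-butyl 2-[(1S,2S)-2-{[(4S)-4-benzyl-2-oxo-1,3-oxazolidin-3-yl]carbonyl}-4-tert-butoxy-1-(2,2-dimethyl-1,3-benzodioxol-5-yl)-4-oxobutyl]propanedioate | O=C([C@@H](CC(=O)OC(C)(C)C)[C@H](c1ccc2OC(C)(C)Oc2c1)C(C(=O)OC(C)(C)C)C(=O)OC(C)(C)C)N1[C@@H](Cc2ccccc2)COC1=O
F8 | step 7 | tert-butyl 2-oxobut-3-ynoate | C#CC(=O)C(=O)OC(C)(C)C
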